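Remark on the chemistry: the target is achiral, and carbinol 16 is made and used as the racemate because its only stereocenter is removed by the oxidation in step 11.

## The problem

Pestalone B is an achiral benzophenone whose ketone carbon carries four ortho substituents. On ring A (A1 OMe, A2 H, A3 CH3, A4 Br, A5 OH, A6 acyl) these are a methoxy and a hydroxy group; on ring B (B1 acyl, B2 CHO, B3 OH, B4 H, B5 OH, B6 prenyl) a formyl and a prenyl group. The bonds from the carbonyl carbon to A6 and to B1 are therefore the hardest to make from two finished arenes, and at least one is better made while its ring does not yet exist. No stereocenter has to be set; the only stereochemical elements on the way are an enoate geometry inherited from a ring and a racemic carbinol that is oxidized away. Ring A poses a regiochemical problem: its two oxygens must be told apart (one methylated, one free), and bromine must enter at A4 beside the free hydroxyl and not at A2. Several groups are fragile: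
- the B2 aldehyde ortho to the diaryl ketone is prone to lactol and hydride-transfer chemistry with base or nucleophiles;
- the prenyl group beside the B5 hydroxyl cyclizes to a chroman in strong acid and reacts with electrophilic halogen;
- a free resorcinol ring B would be halogenated before ring A;
- the C–Br bond would not survive organolithium reagents or hydrogenation.

The enabling feature is that ring A without bromine and O-methyl is a 2-acyl-5-methylresorcinol, symmetric about the A3–A6 axis. Its carbons A1 to A5, with the methyl on A3, are C2 to C6 of 4,6-dimethyl-2H-pyran-2-one, and A6 is that pyranone's C6 methyl carbon. Ring A can therefore arise by isomerization of a pyranone that already carries the finished ring B.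

## Retrosynthesis

**Protecting groups (22 from 21).** Only C–O bonds are cut: the two methoxymethyl ethers on the B3 and B5 oxygens and the dimethyl acetal on the B2 formyl carbon. The ortho-formyl benzophenone tolerates acid better than base, and ring B must stay masked until ring A has been brominated, so one acid step at the very end removes all three groups. The forward reaction must be mild enough to leave the prenyl alkene alone.

**Bromine and O-methyl (21 from 20 from 19).** The A4–Br bond is cut first, then the A1 O–CH3 bond. This order leads back to 19, whose ring A is symmetric, so the forward methylation cannot give a regioisomer; once one oxygen is methylated, A4 is the only free position ortho to the remaining phenol. Carrying bromine earlier would force a choice between two non-equivalent hydroxyls. The forward steps must stop at mono-alkylation and brominate ortho rather than para.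

**Ring A (19 from 17).** The A6–A1 bond is cut and the A1 carbonyl is reconnected through oxygen to A5, which turns the resorcinol 19 into its isomer, pyranone 17. The neighbouring cut, between A6 and the ketone carbon with ring A intact, would require two fully ortho-substituted partners to meet at the carbonyl. Here the ketone carbon is already bonded to A6 while A6 is a CH2 group. All of ring A reduces to commercial pyranone 14. The forward reaction needs Claisen closure at A6 to beat aldol closure.

**Fragment union (17 from 16 from 13 and 14).** The bond between the ketone carbon and the CH2 group (future A6) is cut. Aldol addition of the lithiated pyranone 15 to aldehyde 13, followed by oxidation of carbinol 16, is preferred over direct acylation of the anion, because a doubly ortho-substituted benzoate is a poor acylating agent while the aldehyde is reactive. The synthesis becomes convergent. The forward step needs deprotonation at the C6 methyl of 14 and no dehydration of 16.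

**Differentiating the two carbonyl carbons of ring B (13 from 12 from 11 from 10).** No skeletal bond is cut. The B1 carbon arrives as an ester and must become the aldehyde that the pyranone anion attacks; the B2 formyl group must stay at the aldehyde level to the end. Masking the formyl group of 10 as the acetal 11, reducing the ester to alcohol 12 and oxidizing to 13 achieves this. A direct partial reduction of the hindered ester is not relied on.

**Prenyl group (10 from 9 from 8 from 7).** The B6–CH2 bond is cut by a retro-Claisen operation to the 1,1-dimethylallyl ether on the B5 oxygen of 8. Friedel–Crafts prenylation would give poor regiocontrol and chromans, and aryl-metal prenylation is incompatible with the aldehyde and ester. The B3 hydroxyl of 7 is capped first (8) because a free, chelated B3 hydroxyl would steer the rearrangement to B4. The forward shift must go to the carbon next to the ester, which the acceptor ester and the donor alkoxy group both favour.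

**Ether oxygen–carbon bond (7 from 3 and 6; 6 from 4).** The O–C bond of the tertiary allyl ether is cut to phenol 3 and carbonate 6, which comes from alcohol 4. Palladium catalysis delivers the branched ether that an SN2 alkylation cannot. Only the non-chelated 5-hydroxyl of 3 should react.

**Formyl group (3 from 1).** The B2–CHO bond is cut to commercial methyl 3,5-dihydroxybenzoate 1. Vilsmeier–Haack formylation enters ortho to one hydroxyl and para to the other, next to the ester.

## Roads not taken

Alternative 1: The cut is the bond from A6 to the future ketone carbon, made intramolecularly. The aryloxymethyl ketone A2 would be cyclodehydrated with acid to the 3-arylbenzofuran A1, and oxidative cleavage of the furan double bond would later reveal the ketone and the A5 hydroxyl.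
- Merits: bromine and the methyl ether sit on ring A from the start, the ring A phenol has only one free ortho position, and the tether overcomes the hindrance of the aryl–carbonyl bond.
- Weak points: A1 carries no prenyl group and holds the aldehyde carbon as a pivaloyloxymethyl group. A prenyl group would not survive strong acid or oxidative alkene cleavage, so it must be introduced late at the most hindered position of ring B, followed by pivalate removal and benzylic oxidation.
- Comparison: this road is better on ring A regiochemistry and avoids the late bromination of step 14. Against that, the chosen plan carries prenyl and the masked aldehyde through unchanged, uses no oxidant stronger than IBX near the alkene, and needs fewer steps after the rings are joined.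

Alternative 2: Ring B is cut into 6-methylhept-5-en-2-one A4 and the aroylmethylene malonate A5. With KOt-Bu, the more substituted enolate of A4 would add to A5 and the methyl-side enolate would close onto an ester, giving cyclohexane-1,3-dione A3, which is then aromatized and its ester reduced to the aldehyde.
- Merits: the ring B carbons, the prenyl group included, are assembled in one operation from a cheap ketone; bromine is again in place early; no bond is formed at a hindered arene.
- Weak points: the two enolates of A4 must react in the required order. A3 is a mixture of diastereomers and enol forms. Dehydrogenating a trisubstituted cyclohexanedione to a resorcinol next to a prenyl alkene and an aryl bromide is a demanding oxidation. The ester must then be reduced beside a diaryl ketone.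
- Comparison: this road builds ring B in far fewer steps than steps 1 to 9 here. The chosen plan sets against it that every ring B substituent is placed by aromatic chemistry of known regiochemistry and that ring A is formed at the correct oxidation level with no aromatization step.

Alternative 3: Ring A is cut at A5–A6, A1–A2 and A4–A5. Photochemical Wolff rearrangement of the diazo ketone A7 would give a vinylketene that combines with the methoxyalkyne A8 by (2+2) cycloaddition, four-electron ring opening and six-electron ring closure to the phenol A6.
- Merits: the two ring A oxygens are differentiated in the ring-forming step (OMe from the alkyne, OH from the ketene), regiochemistry is fully programmed, and A8 would come from aldehyde 13 in two steps, so the step count is about equal.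
- Weak points: a diazo ketone and a photochemical step on a late intermediate; possible ketene cycloaddition to the prenyl alkene; an acid-labile alkoxyalkyne carbinol. After the annulation, a diaryl carbinol with four ortho substituents still has to be desilylated and oxidized, and A4 still has to be brominated.
- Comparison: this road is better at oxygen differentiation and saves the methylation. The chosen plan sets against it a reagent-free isomerization in basic methanol, oxidation of the carbinol before ring A exists, and a symmetric product whose methylation is unambiguous.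

Key step: step 12

## Route

Abbreviations used in the steps: ArB = 2-(dimethoxymethyl)-3,5-bis(methoxymethoxy)-6-(3-methylbut-2-en-1-yl)phenyl; MOM = methoxymethyl.

Step 1
Reactants: 1 methyl 3,5-dihydroxybenzoate
Product: 3 methyl 2-formyl-3,5-dihydroxybenzoate, via aryl iminium chloride 2 (not isolated)
Conditions: POCl3, DMF, MeCN, 0 °C to rt; then H2O, 50 °C
Reagents that add atoms: N,N-dimethylformamide, CN(C)C=O (formyl carbon); water, O (formyl oxygen)
Why: Vilsmeier–Haack formylation; the chloroiminium ion should attack C2, ortho to one hydroxyl and para to the other, rather than the carbon between the hydroxyls, and hydrolysis of iminium 2 gives the aldehyde with its 3-hydroxyl chelated.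

Step 2
Reactants: 4 2-methylbut-3-en-2-ol
Product: 6 methyl 2-methylbut-3-en-2-yl carbonate, via lithium alkoxide 5 (not isolated)
Conditions: n-BuLi, THF, −78 °C; then ClCO2Me, −78 °C to rt
Reagents that add atoms: methyl chloroformate, COC(=O)Cl
Why: O-acylation of a tertiary lithium alkoxide with a chloroformate, the standard preparation of tertiary allylic carbonates for allylic substitution.

Step 3
Reactants: 3 methyl 2-formyl-3,5-dihydroxybenzoate; 6 methyl 2-methylbut-3-en-2-yl carbonate
Product: 7 methyl 2-formyl-3-hydroxy-5-[(2-methylbut-3-en-2-yl)oxy]benzoate
Conditions: Pd(PPh3)4 (5 mol %), THF, 0 °C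
Reagents that add atoms: none
Why: Tsuji–Trost O-allylation; zerovalent palladium ionizes 6 with loss of CO2, and the phenoxide should attack the more substituted allyl terminus at low temperature to give the branched ether. Only the 5-hydroxyl should react, because the 3-hydroxyl is held in a hydrogen bond to the formyl group.

Step 4
Reactants: 7 methyl 2-formyl-3-hydroxy-5-[(2-methylbut-3-en-2-yl)oxy]benzoate
Product: 8 methyl 2-formyl-3-(methoxymethoxy)-5-[(2-methylbut-3-en-2-yl)oxy]benzoate
Conditions: NaH, MOMCl, DMF, 0 °C
Reagents that add atoms: chloromethyl methyl ether, COCCl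
Why: Williamson-type MOM protection of the chelated phenol; capping this oxygen removes the OH···O=C chelate that would otherwise fix the ring bonds and direct the coming Claisen shift to C4 between the two oxygens.

Step 5
Reactants: 8 methyl 2-formyl-3-(methoxymethoxy)-5-[(2-methylbut-3-en-2-yl)oxy]benzoate
Product: 9 methyl 2-formyl-5-hydroxy-3-(methoxymethoxy)-6-(3-methylbut-2-en-1-yl)benzoate
Conditions: PhMe, 120 °C, sealed tube
Reagents that add atoms: none
Why: Aromatic Claisen rearrangement ([3,3] shift, then enolization) turns the 1,1-dimethylallyl ether into a 3-methylbut-2-enyl group on an ortho carbon. C6 should be preferred over C4 because it lies toward the meta ester (acceptor) and away from the meta alkoxy group (donor), the known meta-substituent pattern of this rearrangement.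

Step 6
Reactants: 9 methyl 2-formyl-5-hydroxy-3-(methoxymethoxy)-6-(3-methylbut-2-en-1-yl)benzoate
Product: 10 methyl 2-formyl-3,5-bis(methoxymethoxy)-6-(3-methylbut-2-en-1-yl)benzoate
Conditions: NaH, MOMCl, DMF, 0 °C
Reagents that add atoms: chloromethyl methyl ether, COCCl
Why: Williamson-type MOM protection of the liberated phenol, which is acidic because it is para to the formyl group.

Step 7
Reactants: 10 methyl 2-formyl-3,5-bis(methoxymethoxy)-6-(3-methylbut-2-en-1-yl)benzoate
Product: 11 methyl 2-(dimethoxymethyl)-3,5-bis(methoxymethoxy)-6-(3-methylbut-2-en-1-yl)benzoate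
Conditions: HC(OMe)3, MeOH, PPTS (cat.), rt; Et3N quench
Reagents that add atoms: trimethyl orthoformate, COC(OC)OC; methanol, CO (source of the two methoxy groups)
Why: Acid-catalysed acetalization with orthoformate as water scavenger; the pyridinium catalyst at room temperature should leave the aryl MOM ethers intact, and the acetal keeps the B2 formyl carbon out of the next three steps.

Step 8
Reactants: 11 methyl 2-(dimethoxymethyl)-3,5-bis(methoxymethoxy)-6-(3-methylbut-2-en-1-yl)benzoate
Product: 12 [2-(dimethoxymethyl)-3,5-bis(methoxymethoxy)-6-(3-methylbut-2-en-1-yl)phenyl]methanol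
Conditions: LiAlH4, THF, 0 °C to rt; then H2O, aq NaOH, H2O
Reagents that add atoms: none
Why: Hydride reduction of a hindered ester to the primary alcohol; acetal, MOM ethers and alkene are inert, and the basic work-up avoids closure of the hydroxy acetal to a cyclic methyl acetal.

Step 9
Reactants: 12 [2-(dimethoxymethyl)-3,5-bis(methoxymethoxy)-6-(3-methylbut-2-en-1-yl)phenyl]methanol
Product: 13 2-(dimethoxymethyl)-3,5-bis(methoxymethoxy)-6-(3-methylbut-2-en-1-yl)benzaldehyde
Conditions: MnO2, CH2Cl2, rt
Reagents that add atoms: none
Why: MnO2 oxidation of a benzylic alcohol to the aldehyde under neutral heterogeneous conditions, with no over-oxidation and no acid to touch the acetal.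

Step 10
Reactants: 13 2-(dimethoxymethyl)-3,5-bis(methoxymethoxy)-6-(3-methylbut-2-en-1-yl)benzaldehyde; 14 4,6-dimethyl-2H-pyran-2-one
Product: 16 6-[2-(ArB)-2-hydroxyethyl]-4-methyl-2H-pyran-2-one (racemic), via lithiated pyranone 15 (not isolated)
Conditions: LiN(i-Pr)2, THF, −78 °C; then 13, −78 °C; AcOH, −78 °C
Reagents that add atoms: none
Why: Vinylogous aldol addition; the amide base should remove a proton from the C6 methyl group, whose anion is delocalized through both ring double bonds to the carbonyl, and 15 adds to the non-enolizable aldehyde. The cold acetic acid quench should prevent dehydration and retro-aldol cleavage; the new carbinol center is racemic and is removed in step 11.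

Step 11
Reactants: 16 6-[2-(ArB)-2-hydroxyethyl]-4-methyl-2H-pyran-2-one (racemic)
Product: 17 6-[2-(ArB)-2-oxoethyl]-4-methyl-2H-pyran-2-one
Conditions: IBX, DMSO, rt
Reagents that add atoms: none
Why: IBX oxidation of a β-hydroxy carbonyl compound to the β-dicarbonyl level under non-acidic conditions; alkene, acetal and MOM ethers are tolerated.

Step 12
Reactants: 17 6-[2-(ArB)-2-oxoethyl]-4-methyl-2H-pyran-2-one
Product: 19 (2,6-dihydroxy-4-methylphenyl)(ArB)methanone, via methyl Z-enoate 18 (not isolated)
Conditions: Mg(OMe)2 (4 equiv), MeOH, reflux; then aq NH4Cl, 0 °C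
Reagents that add atoms: none
Why: Methoxide adds to the lactone carbonyl C2 and the acyl–oxygen bond breaks, giving the magnesium-chelated β-diketonate of methyl Z-enoate 18, whose Z geometry is that of the ring C3=C4 bond and keeps the ester beside the diketone. The central carbon A6 of the diketonate then attacks the ester carbonyl in a 6-exo-trig Claisen acylation that forms A6–A1 and closes ring A; methoxide leaves and the acylcyclohexenedione tautomerizes irreversibly to the resorcinol, so the step is a net isomerization. The closest known reaction type is the base-induced conversion of 6-(2-oxoalkyl)-2-pyranones into 2-acylresorcinols, the laboratory counterpart of polyketide Claisen cyclization. No stereocenter is formed. The step needs Claisen closure at A6 to win over aldol attack of the dienolate carbon A2 on the aryl ketone. Magnesium chelation should localize nucleophilicity at A6, and the ring B carbonyl is screened by its two ortho substituents. Acetal, MOM ethers and the prenyl group are inert to methoxide, and the weakly acidic cold quench should spare the acetal.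

Step 13
Reactants: 19 (2,6-dihydroxy-4-methylphenyl)(ArB)methanone
Product: 20 (2-hydroxy-6-methoxy-4-methylphenyl)(ArB)methanone
Conditions: MeI (1.05 equiv), K2CO3, acetone, rt
Reagents that add atoms: iodomethane, CI
Why: Williamson O-methylation; the two hydroxyls are equivalent by symmetry, so there is no regiochemical issue, and after the first methylation the remaining hydroxyl is chelated to the ketone and much less nucleophilic, so one equivalent should stop at the monoether.

Step 14
Reactants: 20 (2-hydroxy-6-methoxy-4-methylphenyl)(ArB)methanone
Product: 21 (3-bromo-2-hydroxy-6-methoxy-4-methylphenyl)(ArB)methanone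
Conditions: NBS (1.0 equiv), i-Pr2NH (10 mol %), CH2Cl2, −78 to 0 °C
Reagents that add atoms: N-bromosuccinimide, O=C1CCC(=O)N1Br
Why: Amine-mediated ortho-bromination of a phenol with NBS, in which the N-bromoamine is delivered through a hydrogen bond to the phenol; A4 is the only free position ortho to the hydroxyl. One equivalent at low temperature should spare the prenyl alkene and ring B, whose oxygens are capped and whose free position is para to the ketone.

Step 15
Reactants: 21 (3-bromo-2-hydroxy-6-methoxy-4-methylphenyl)(ArB)methanone
Product: 22 pestalone B, 2-(3-bromo-2-hydroxy-6-methoxy-4-methylbenzoyl)-4,6-dihydroxy-3-(3-methylbut-2-en-1-yl)benzaldehyde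
Conditions: 2 M aq HCl, THF–MeOH, rt to 40 °C
Reagents that add atoms: water, O (aldehyde oxygen)
Why: Acid-catalysed hydrolysis cleaves both aryl MOM ethers and the dimethyl acetal in one operation. Acid is chosen because the ortho-formyl benzophenone is base-sensitive, and dilute acid at or below 40 °C should leave the prenyl group uncyclized.

## Compound list

1 | methyl 3,5-dihydroxybenzoate | COC(=O)c1cc(O)cc(O)c1 | starting material
2 | N-{[2,4-dihydroxy-6-(methoxycarbonyl)phenyl]methylidene}-N-methylmethanaminium chloride | COC(=O)c1cc(O)cc(O)c1C=[N+](C)C.[Cl-] | intermediate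
3 | methyl 2-formyl-3,5-dihydroxybenzoate | COC(=O)c1cc(O)cc(O)c1C=O | intermediate
4 | 2-methylbut-3-en-2-ol | CC(C)(O)C=C | starting material
5 | lithium 2-methylbut-3-en-2-olate | [Li+].[O-]C(C)(C)C=C | intermediate
6 | methyl 2-methylbut-3-en-2-yl carbonate | COC(=O)OC(C)(C)C=C | intermediate
7 | methyl 2-formyl-3-hydroxy-5-[(2-methylbut-3-en-2-yl)oxy]benzoate | COC(=O)c1cc(OC(C)(C)C=C)cc(O)c1C=O | intermediate
8 | methyl 2-formyl-3-(methoxymethoxy)-5-[(2-methylbut-3-en-2-yl)oxy]benzoate | COC(=O)c1cc(OC(C)(C)C=C)cc(OCOC)c1C=O | intermediate
9 | methyl 2-formyl-5-hydroxy-3-(methoxymethoxy)-6-(3-methylbut-2-en-1-yl)benzoate | COC(=O)c1c(CC=C(C)C)c(O)cc(OCOC)c1C=O | intermediate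
10 | methyl 2-formyl-3,5-bis(methoxymethoxy)-6-(3-methylbut-2-en-1-yl)benzoate | COC(=O)c1c(CC=C(C)C)c(OCOC)cc(OCOC)c1C=O | intermediate
11 | methyl 2-(dimethoxymethyl)-3,5-bis(methoxymethoxy)-6-(3-methylbut-2-en-1-yl)benzoate | COC(=O)c1c(CC=C(C)C)c(OCOC)cc(OCOC)c1C(OC)OC | intermediate
12 | [2-(dimethoxymethyl)-3,5-bis(methoxymethoxy)-6-(3-methylbut-2-en-1-yl)phenyl]methanol | OCc1c(CC=C(C)C)c(OCOC)cc(OCOC)c1C(OC)OC | intermediate
13 | 2-(dimethoxymethyl)-3,5-bis(methoxymethoxy)-6-(3-methylbut-2-en-1-yl)benzaldehyde | O=Cc1c(CC=C(C)C)c(OCOC)cc(OCOC)c1C(OC)OC | intermediate
14 | 4,6-dimethyl-2H-pyran-2-one | CC1=CC(=O)OC(C)=C1 | starting material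
15 | [(4-methyl-2-oxo-2H-pyran-6-yl)methyl]lithium (delocalized trienolate) | [Li+].[CH2-]C1=CC(C)=CC(=O)O1 | intermediate
16 | 6-{2-[2-(dimethoxymethyl)-3,5-bis(methoxymethoxy)-6-(3-methylbut-2-en-1-yl)phenyl]-2-hydroxyethyl}-4-methyl-2H-pyran-2-one (racemic) | COC(OC)c1c(OCOC)cc(OCOC)c(CC=C(C)C)c1C(O)CC1=CC(C)=CC(=O)O1 | intermediate
17 | 6-{2-[2-(dimethoxymethyl)-3,5-bis(methoxymethoxy)-6-(3-methylbut-2-en-1-yl)phenyl]-2-oxoethyl}-4-methyl-2H-pyran-2-one | COC(OC)c1c(OCOC)cc(OCOC)c(CC=C(C)C)c1C(=O)CC1=CC(C)=CC(=O)O1 | intermediate
18 | methyl (2Z)-7-[2-(dimethoxymethyl)-3,5-bis(methoxymethoxy)-6-(3-methylbut-2-en-1-yl)phenyl]-3-methyl-5,7-dioxohept-2-enoate (magnesium chelate in the flask) | COC(=O)/C=C(C)\CC(=O)CC(=O)c1c(CC=C(C)C)c(OCOC)cc(OCOC)c1C(OC)OC | intermediate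
19 | [2-(dimethoxymethyl)-3,5-bis(methoxymethoxy)-6-(3-methylbut-2-en-1-yl)phenyl](2,6-dihydroxy-4-methylphenyl)methanone | COC(OC)c1c(OCOC)cc(OCOC)c(CC=C(C)C)c1C(=O)c1c(O)cc(C)cc1O | intermediate
20 | [2-(dimethoxymethyl)-3,5-bis(methoxymethoxy)-6-(3-methylbut-2-en-1-yl)phenyl](2-hydroxy-6-methoxy-4-methylphenyl)methanone | COC(OC)c1c(OCOC)cc(OCOC)c(CC=C(C)C)c1C(=O)c1c(O)cc(C)cc1OC | intermediate
21 | (3-bromo-2-hydroxy-6-methoxy-4-methylphenyl)[2-(dimethoxymethyl)-3,5-bis(methoxymethoxy)-6-(3-methylbut-2-en-1-yl)phenyl]methanone | COC(OC)c1c(OCOC)cc(OCOC)c(CC=C(C)C)c1C(=O)c1c(O)c(Br)c(C)cc1OC | intermediate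
22 | pestalone B, 2-(3-bromo-2-hydroxy-6-methoxy-4-methylbenzoyl)-4,6-dihydroxy-3-(3-methylbut-2-en-1-yl)benzaldehyde | COc1cc(C)c(Br)c(O)c1C(=O)c1c(C=O)c(O)cc(O)c1CC=C(C)C | target

## Step count and least certain steps

Total: 15 steps. Longest linear sequence: 14 steps (steps 1 and 3 to 15, from methyl 3,5-dihydroxybenzoate 1); step 2 is a one-step side branch.

**Step 12 (key step).** The most likely failures are aldol closure through the dienolate carbon A2 onto the aryl ketone, retro-Claisen cleavage of the diketone by methoxide, or reclosure to the pyranone because the hindered diketonate acylates slowly. The fallback gives up the ring synthesis and joins a finished ring A to aldehyde 13. Commercial 3-methoxy-5-methylphenol would be protected with 2-(trimethylsilyl)ethoxymethyl chloride to give 1-methoxy-3-methyl-5-{[2-(trimethylsilyl)ethoxy]methoxy}benzene F1. Lithiation with n-BuLi between the two oxygens would give the aryllithium F2, which adds to 13 to give the diaryl carbinol F3. IBX oxidation would give the diaryl ketone F4, and Bu4NF would remove the silylethoxymethyl group while leaving the MOM ethers. This sets out from 13 and returns to the route at 20.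

**Step 5.** The rearrangement may go to C4 between the two oxygens, or the tertiary allyl group may be lost as isoprene on heating. The fallback avoids the sigmatropic shift. Phenol 3 would be brominated with NBS at the position ortho to the free and para to the chelated hydroxyl, as 2,4-dihydroxybenzaldehyde is, to give methyl 2-bromo-6-formyl-3,5-dihydroxybenzoate F5. Both hydroxyls would be protected (NaH, MOMCl) to give methyl 2-bromo-6-formyl-3,5-bis(methoxymethoxy)benzoate F6. Stille coupling with tributyl(3-methylbut-2-en-1-yl)stannane and Pd(PPh3)4 in DMF would then install the prenyl group. This sets out from 3 and returns at 10.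

**Step 3.** The phenoxide may attack the primary allyl terminus, the branched ether may isomerize to the linear prenyl ether on prolonged contact with the catalyst, or both hydroxyls may be allylated. The fallback builds the tertiary ether by propargylation. Phenol 3 would be alkylated with 3-chloro-3-methylbut-1-yne (K2CO3, KI, CuI cat., acetone) to give methyl 2-formyl-3-hydroxy-5-[(2-methylbut-3-yn-2-yl)oxy]benzoate F7, and the alkyne would be semihydrogenated with H2 over Pd/CaCO3 poisoned with Pb(OAc)2. This sets out from 3 and returns at 7.

**Step 14.** Electrophilic bromine may add to the prenyl double bond, or substitution may occur at A2 or at B4. The fallback brominates when ring A is most activated and has no regiochemical choice. The symmetric resorcinol 19 would be treated with one equivalent of NBS at −78 °C to give (3-bromo-2,6-dihydroxy-4-methylphenyl)(ArB)methanone F8, which would then be mono-methylated with MeI and K2CO3. The methylation is expected to favour the hydroxyl remote from bromine, because the bromine-flanked one is more hindered and more strongly chelated; this selectivity is the price of the fallback and would have to be checked. It sets out from 19 and returns at 21.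

**Step 15.** Acid may add the B5 hydroxyl across the prenyl double bond to form a chroman, or the liberated aldehyde may react further with the neighbouring ketone during a long exposure. The fallback separates the two deprotections and avoids protic acid for the phenols. The acetal of 21 would be hydrolysed alone with PPTS in wet acetone to give 2-(3-bromo-2-hydroxy-6-methoxy-4-methylbenzoyl)-4,6-bis(methoxymethoxy)-3-(3-methylbut-2-en-1-yl)benzaldehyde F9. The aryl MOM ethers would then be converted to silyl ethers with TMSOTf and 2,2'-bipyridyl in MeCN at 0 °C and released with water. This sets out from 21 and returns at 22.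

## Further compounds

F1 | step 12 | 1-methoxy-3-methyl-5-{[2-(trimethylsilyl)ethoxy]methoxy}benzene | COc1cc(C)cc(OCOCC[Si](C)(C)C)c1
F2 | step 12 | (2-methoxy-4-methyl-6-{[2-(trimethylsilyl)ethoxy]methoxy}phenyl)lithium | [Li]c1c(OC)cc(C)cc1OCOCC[Si](C)(C)C
F3 | step 12 | [2-(dimethoxymethyl)-3,5-bis(methoxymethoxy)-6-(3-methylbut-2-en-1-yl)phenyl](2-methoxy-4-methyl-6-{[2-(trimethylsilyl)ethoxy]methoxy}phenyl)methanol (racemic) | COC(OC)c1c(OCOC)cc(OCOC)c(CC=C(C)C)c1C(O)c1c(OC)cc(C)cc1OCOCC[Si](C)(C)C
F4 | step 12 | [2-(dimethoxymethyl)-3,5-bis(methoxymethoxy)-6-(3-methylbut-2-en-1-yl)phenyl](2-methoxy-4-methyl-6-{[2-(trimethylsilyl)ethoxy]methoxy}phenyl)methanone | COC(OC)c1c(OCOC)cc(OCOC)c(CC=C(C)C)c1C(=O)c1c(OC)cc(C)cc1OCOCC[Si](C)(C)C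
F5 | step 5 | methyl 2-bromo-6-formyl-3,5-dihydroxybenzoate | COC(=O)c1c(Br)c(O)cc(O)c1C=O
F6 | step 5 | methyl 2-bromo-6-formyl-3,5-bis(methoxymethoxy)benzoate | COC(=O)c1c(Br)c(OCOC)cc(OCOC)c1C=O
F7 | step 3 | methyl 2-formyl-3-hydroxy-5-[(2-methylbut-3-yn-2-yl)oxy]benzoate | COC(=O)c1cc(OC(C)(C)C#C)cc(O)c1C=O
F8 | step 14 | (3-bromo-2,6-dihydroxy-4-methylphenyl)[2-(dimethoxymethyl)-3,5-bis(methoxymethoxy)-6-(3-methylbut-2-en-1-yl)phenyl]methanone | COC(OC)c1c(OCOC)cc(OCOC)c(CC=C(C)C)c1C(=O)c1c(O)cc(C)c(Br)c1O
F9 | step 15 | 2-(3-bromo-2-hydroxy-6-methoxy-4-methylbenzoyl)-4,6-bis(methoxymethoxy)-3-(3-methylbut-2-en-1-yl)benzaldehyde | COc1cc(C)c(Br)c(O)c1C(=O)c1c(C=O)c(OCOC)cc(OCOC)c1CC=C(C)C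
A1 | alternative 1 | [2-(7-bromo-4-methoxy-6-methyl-1-benzofuran-3-yl)-4,6-bis(2,2-dimethylpropanoyloxy)phenyl]methyl 2,2-dimethylpropanoate | COc1cc(C)c(Br)c2occ(-c3cc(OC(=O)C(C)(C)C)cc(OC(=O)C(C)(C)C)c3COC(=O)C(C)(C)C)c12
A2 | alternative 1 | {2-[2-(2-bromo-5-methoxy-3-methylphenoxy)acetyl]-4,6-bis(2,2-dimethylpropanoyloxy)phenyl}methyl 2,2-dimethylpropanoate | COc1cc(C)c(Br)c(OCC(=O)c2cc(OC(=O)C(C)(C)C)cc(OC(=O)C(C)(C)C)c2COC(=O)C(C)(C)C)c1
A3 | alternative 2 | ethyl 2-[3-bromo-6-methoxy-2-(methoxymethoxy)-4-methylbenzoyl]-3-(3-methylbut-2-en-1-yl)-4,6-dioxocyclohexane-1-carboxylate (mixture of diastereomers and enol forms) | CCOC(=O)C1C(=O)CC(=O)C(CC=C(C)C)C1C(=O)c1c(OC)cc(C)c(Br)c1OCOC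
A4 | alternative 2 | 6-methylhept-5-en-2-one | CC(=O)CCC=C(C)C
A5 | alternative 2 | diethyl 2-{2-[3-bromo-6-methoxy-2-(methoxymethoxy)-4-methylphenyl]-2-oxoethylidene}propanedioate | CCOC(=O)C(=CC(=O)c1c(OC)cc(C)c(Br)c1OCOC)C(=O)OCC
A6 | alternative 3 | 2-{[2-(dimethoxymethyl)-3,5-bis(methoxymethoxy)-6-(3-methylbut-2-en-1-yl)phenyl]{[tert-butyl(dimethyl)silyl]oxy}methyl}-3-methoxy-5-methylphenol (racemic) | COc1cc(C)cc(O)c1C(O[Si](C)(C)C(C)(C)C)c1c(C(OC)OC)c(OCOC)cc(OCOC)c1CC=C(C)C
A7 | alternative 3 | 1-diazo-3-methylbut-3-en-2-one | C=C(C)C(=O)C=[N+]=[N-]
A8 | alternative 3 | tert-butyl({1-[2-(dimethoxymethyl)-3,5-bis(methoxymethoxy)-6-(3-methylbut-2-en-1-yl)phenyl]-3-methoxyprop-2-yn-1-yl}oxy)dimethylsilane (racemic) | COC#CC(O[Si](C)(C)C(C)(C)C)c1c(C(OC)OC)c(OCOC)cc(OCOC)c1CC=C(C)C
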